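One falling exponential cannot pass through a target that first rises, but from 1.00 min on, both earlier runs only fall.

in all of them: gas phase 4.7 mM (held)

| run | substrate | remark | time |
|---|---|---|---|
| south-west | 0.14 M | run made earlier |  |
| south-east | 0.22 M | run made earlier |  |
| flask | 0.10 M |  | 2.5 min |

| run | time / min | target / % |
|---|---|---|
| south-west | 0.333 | 6.6 |
| south-west | 0.667 | 9.2 |
| south-west | 1.00 | 9.4 |
| south-west | 1.33 | 8.6 |
| south-west | 2.00 | 5.5 |
| south-west | 2.50 | 3.8 |
| south-east | 0.167 | 3.0 |
| south-east | 0.417 | 6.2 |
| south-east | 0.667 | 8.1 |
| south-east | 1.00 | 8.7 |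
| south-east | 1.50 | 6.9 |
| south-east | 2.00 | 5.1 |
| south-east | 2.50 | 3.8 |

(scatter of a reading: 0.3 percentage points)

- amount of target at 2.5 min, in percent of the substrate charged
- concentration of dissolved gas in solution at 2.5 min, in percent of saturation

Over that stretch, the net loss can be written as dc_target/dt = −λ·c_target, which integrates to

c_target(late) = c_target(early)·exp(−λ·Δt), with early at 1.00 min and late at 2.5 min.

The south-west run gives λ = 0.604 min⁻¹ and the south-east run 0.552 min⁻¹. The south-west run, with less substrate, falls faster and starts higher, at 9.4% against 8.7%. In reciprocal substrate, the flask lies 1.10 of the step between the runs beyond south-west. Continuing both trends gives the flask its fall constant, the mean apparent first-order loss of target per minute over the stretch: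

λ = 0.661 min⁻¹, early target = 10.2%

High start with the south-west fall: 4.11%
South-west start with the flask's fall: 3.49%
Own estimate, both continued: 3.78%

The forecast, reckoned separately, says “the dissolved gas then destroys it” and gives 3.7% (2.9% to 4.5%), inside this bracket, with 55% of saturation.

The flask gives 3.59%, also inside, and 90.3% of saturation, above the forecast's range.

    gas phase ⇌ dissolved gas, rate k1*(csat - [dissolved gas]) (kL = 0.250 s⁻¹)
    substrate + dissolved gas ⇌ target (K = 160 M⁻¹, k = 2.50 M⁻¹ s⁻¹)
    substrate → side product (k = 0.0130 s⁻¹)
    dissolved gas + target → over-reaction product (k = 5.30 M⁻¹ s⁻¹)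

With λ, the flask's 9.15% at 1.25 min carries forward to 4.00%, and its end value carries back to 9.68% for a neighbouring flask of the same charge, which held 10.1% at 1.0 min. Up to 0.625 min, substrate in the flask passed into side product and, with dissolved gas, into target, which stood at 10.0%. With dissolved gas at 76.0% of saturation by 1.25 min, target went on passing with it into over-reaction product, which reached 19.6% at 2.50 min.

All runs are simulated on assumed constants; the scatter is artificial.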